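**Retrosynthetic overview**
- The C8 prenyl group is installed last, by moving it from O5 to C8 (Eu(III)-catalysed para-Claisen–Cope shift); no ring is formed, and until then the O-prenyl group blocks the future 5-OH.
- Ring C, the only ring made, comes from the open 2'-hydroxychalcone by a catalyst-controlled, chalcone-isomerase-type 6-endo oxa-Michael closure that sets C2 (S) directly.
- The chalcone comes from a Claisen–Schmidt union of mono-O-prenylated 2',6'-dihydroxy-4'-methoxyacetophenone with unprotected 4-hydroxybenzaldehyde.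
- Ring order: rings A and B are bought as aromatics; ring C is closed in step 3. Four steps, no protecting groups.

Assumption: the epi-quinidine thiourea in step 3 is taken to give the 2S enantiomer (I could not confirm which pseudoenantiomer does); this is checked by CD on 7 (2S-flavanones: positive Cotton effect near 330 nm, negative near 290 nm), and if it is 2R the epi-quinine pseudoenantiomer is used with nothing else changed.

**Route**

Step 1
Reactants: 1 2',6'-dihydroxy-4'-methoxyacetophenone; 2 prenyl bromide (1-bromo-3-methylbut-2-ene)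
Product: 3 1-[2-hydroxy-4-methoxy-6-(3-methylbut-2-en-1-yloxy)phenyl]ethan-1-one
Conditions: 2 (1.05 equiv), K2CO3 (1.2 equiv), acetone, reflux, 6 h
Reagents that add atoms: prenyl bromide (compound 2), CC(C)=CCBr
Why: Williamson ether synthesis on a C2-symmetric diphenol, which stops at the mono-ether because the remaining OH is then locked in a strong hydrogen bond to the acetyl C=O and is poorly nucleophilic; no stereocentre is formed.

Step 2
Reactants: 3 1-[2-hydroxy-4-methoxy-6-(3-methylbut-2-en-1-yloxy)phenyl]ethan-1-one; 4 4-hydroxybenzaldehyde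
Product: 6 (E)-1-[2-hydroxy-4-methoxy-6-(3-methylbut-2-en-1-yloxy)phenyl]-3-(4-hydroxyphenyl)prop-2-en-1-one, via aldol adduct 5 (not isolated)
Conditions: KOH (50% aq., 10 equiv), EtOH, 0 °C to rt, 48 h; then 1 M HCl to pH 5 at 0 °C
Reagents that add atoms: none
Why: Claisen–Schmidt (crossed aldol) condensation in which the acetophenone enolate adds to the non-enolisable aldehyde and E1cB dehydration of 5 gives the (E)-enone, while in concentrated KOH the product stays open as its phenoxide (as in the usual preparation of 4-hydroxy-2'-hydroxy-4',6'-dialkoxychalcones) so no racemic flavanone forms; no stereocentre survives.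

Step 3
Reactants: 6 (E)-1-[2-hydroxy-4-methoxy-6-(3-methylbut-2-en-1-yloxy)phenyl]-3-(4-hydroxyphenyl)prop-2-en-1-one
Product: 7 (2S)-2-(4-hydroxyphenyl)-7-methoxy-5-(3-methylbut-2-en-1-yloxy)chroman-4-one
Conditions: 1-[3,5-bis(trifluoromethyl)phenyl]-3-[(8R,9R)-6'-methoxycinchonan-9-yl]thiourea (epi-quinidine thiourea, 20 mol %), PhCl, 40 °C, about 72 h, stopped at full conversion
Reagents that add atoms: none
Why: Proposed new method: a chalcone-isomerase-mimetic asymmetric intramolecular oxa-Michael addition (6-endo-trig, an isomerisation with no by-product) in which the quinuclidine nitrogen acts as general base on the 2'-OH while the thiourea NH pair replaces the internal hydrogen bond to the enone C=O, so the phenoxide is delivered to one enantioface of Cβ inside a chiral ion pair and the enolate is protonated by the quinuclidinium, setting C2 (S) under catalyst control; the 6'-prenyloxy group leaves only one phenol able to close (fixing the regiochemistry) and twists the aroyl group so that the flavanone is strongly favoured and the retro-addition that would racemise it is slow; the closest known reaction types are the cinchona-base/thiourea-catalysed enantioselective cyclisation of 2'-hydroxychalcones and the thiourea-catalysed oxa-Michael cyclisation of α-alkoxycarbonyl-activated chalcones, neither shown for an electron-rich 6'-alkoxy chalcone with a free 4-OH.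

Step 4
Reactants: 7 (2S)-2-(4-hydroxyphenyl)-7-methoxy-5-(3-methylbut-2-en-1-yloxy)chroman-4-one
Product: 10 (2S)-5-hydroxy-2-(4-hydroxyphenyl)-7-methoxy-8-(3-methylbut-2-en-1-yl)chroman-4-one (Mundulea flavanone B), via ortho-Claisen dienone 8 (not isolated), via para-dienone 9 (not isolated)
Conditions: Eu(fod)3 (15 mol %), acid-free CHCl3, 60 °C (sealed tube), 24 h; neutral work-up
Reagents that add atoms: none
Why: Eu(III)-catalysed aromatic para-Claisen–Cope rearrangement (an isomerisation with no by-product), in which Eu chelated between C4=O and O5 accelerates the [3,3] shift of the prenyl ether to C6 (reverse-prenyl dienone 8), a second [3,3] Cope shift carries the group to C8 and restores the linear prenyl unit (dienone 9), and tautomerisation gives the hydrogen-bonded 5-OH phenol; C2 is not involved and keeps its S configuration.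

**Compound list**
1 | 2',6'-dihydroxy-4'-methoxyacetophenone | CC(=O)c1c(O)cc(OC)cc1O | starting material
2 | prenyl bromide (1-bromo-3-methylbut-2-ene) | CC(C)=CCBr | starting material
3 | 1-[2-hydroxy-4-methoxy-6-(3-methylbut-2-en-1-yloxy)phenyl]ethan-1-one | CC(=O)c1c(O)cc(OC)cc1OCC=C(C)C | intermediate
4 | 4-hydroxybenzaldehyde | O=Cc1ccc(O)cc1 | starting material
5 | 3-hydroxy-1-[2-hydroxy-4-methoxy-6-(3-methylbut-2-en-1-yloxy)phenyl]-3-(4-hydroxyphenyl)propan-1-one (racemic aldol adduct, not isolated) | COc1cc(O)c(C(=O)CC(O)c2ccc(O)cc2)c(OCC=C(C)C)c1 | intermediate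
6 | (E)-1-[2-hydroxy-4-methoxy-6-(3-methylbut-2-en-1-yloxy)phenyl]-3-(4-hydroxyphenyl)prop-2-en-1-one | COc1cc(O)c(C(=O)/C=C/c2ccc(O)cc2)c(OCC=C(C)C)c1 | intermediate
7 | (2S)-2-(4-hydroxyphenyl)-7-methoxy-5-(3-methylbut-2-en-1-yloxy)chroman-4-one | COc1cc(OCC=C(C)C)c2c(c1)O[C@H](c1ccc(O)cc1)CC2=O | intermediate
8 | (2S)-2-(4-hydroxyphenyl)-7-methoxy-6-(2-methylbut-3-en-2-yl)-2,3-dihydro-4H-chromene-4,5(6H)-dione (ortho-Claisen dienone, C6 epimers, not isolated) | COC1=CC2=C(C(=O)C[C@@H](c3ccc(O)cc3)O2)C(=O)C1C(C)(C)C=C | intermediate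
9 | (2S)-2-(4-hydroxyphenyl)-7-methoxy-8-(3-methylbut-2-en-1-yl)-2,3-dihydro-4H-chromene-4,5(8H)-dione (para-dienone, C8 epimers, not isolated) | COC1=CC(=O)C2=C(O[C@H](c3ccc(O)cc3)CC2=O)C1CC=C(C)C | intermediate
10 | (2S)-5-hydroxy-2-(4-hydroxyphenyl)-7-methoxy-8-(3-methylbut-2-en-1-yl)chroman-4-one (Mundulea flavanone B) | COc1cc(O)c2c(c1CC=C(C)C)O[C@H](c1ccc(O)cc1)CC2=O | target

**Totals**
Total step count: 4. Longest linear sequence: 4 (1 → 3 → 6 → 7 → 10).

**Steps most likely to fail, with fallbacks**

Step 3 (most risky). The chalcone is electron-rich, unactivated and carries a free 4-OH, so the closure may be slow or poorly selective, and ee can erode by retro-addition if the reaction is left too long. The fallback sets out from 6 and comes back at 7, giving up catalyst control in favour of resolution with recycling. 6 is cyclised with NaOAc in refluxing EtOH to the racemate, that is 7 together with its mirror image (2R)-2-(4-hydroxyphenyl)-7-methoxy-5-(3-methylbut-2-en-1-yloxy)chroman-4-one F1. Preparative chiral SFC (amylose tris(3,5-dimethylphenylcarbamate) phase, CO2/MeOH) delivers 7. F1 is returned to NaOAc/EtOH at reflux, where ring opening to 6 and re-closure racemise it for the next pass.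

Step 4. The free 4'-phenol may bind Eu(III) and slow the shift, and forcing it thermally would favour the 6-(1,1-dimethylallyl) isomer and erode ee. The fallback sets out from 7 and comes back at 10 by masking the phenol. 7 is acetylated (Ac2O, pyridine, 0 °C) to 4-[(2S)-7-methoxy-5-(3-methylbut-2-en-1-yloxy)-4-oxochroman-2-yl]phenyl acetate F2. Eu(fod)3 (10 mol %, CHCl3, 60 °C) then carries F2 through the acetylated ortho-Claisen dienone F3 and the acetylated para-dienone F4, neither isolated, to 4-[(2S)-5-hydroxy-7-methoxy-8-(3-methylbut-2-en-1-yl)-4-oxochroman-2-yl]phenyl acetate F5. Neutral enzymatic transesterification (immobilised Candida antarctica lipase B, n-BuOH, MTBE, 40 °C) removes the acetate without base, so without retro-Michael racemisation, and gives 10.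

Step 2. Phenoxide formation on 4 deactivates the aldehyde, so the condensation may stall or give a low yield. The fallback sets out from 3 and 4 and comes back at 6 by masking the phenol as a base-stable acetal. 4 is converted (3,4-dihydro-2H-pyran, PPTS, CH2Cl2) into 4-(tetrahydro-2H-pyran-2-yloxy)benzaldehyde F6, which can also be bought. Claisen–Schmidt reaction of 3 with F6 (KOH, EtOH, rt) runs through the THP-protected aldol adduct F7, not isolated, to (E)-1-[2-hydroxy-4-methoxy-6-(3-methylbut-2-en-1-yloxy)phenyl]-3-[4-(tetrahydro-2H-pyran-2-yloxy)phenyl]prop-2-en-1-one F8. PPTS in MeOH at 40 °C then frees the phenol and returns 6; the aryl prenyl ether tolerates this mild acid.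

**Further compounds**
F1 | step 3 | (2R)-2-(4-hydroxyphenyl)-7-methoxy-5-(3-methylbut-2-en-1-yloxy)chroman-4-one | COc1cc(OCC=C(C)C)c2c(c1)O[C@@H](c1ccc(O)cc1)CC2=O
F2 | step 4 | 4-[(2S)-7-methoxy-5-(3-methylbut-2-en-1-yloxy)-4-oxochroman-2-yl]phenyl acetate | COc1cc(OCC=C(C)C)c2c(c1)O[C@H](c1ccc(OC(C)=O)cc1)CC2=O
F3 | step 4 | 4-[(2S)-7-methoxy-6-(2-methylbut-3-en-2-yl)-4,5-dioxo-3,4,5,6-tetrahydro-2H-chromen-2-yl]phenyl acetate (acetylated ortho-Claisen dienone, C6 epimers, not isolated) | COC1=CC2=C(C(=O)C[C@@H](c3ccc(OC(C)=O)cc3)O2)C(=O)C1C(C)(C)C=C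
F4 | step 4 | 4-[(2S)-7-methoxy-8-(3-methylbut-2-en-1-yl)-4,5-dioxo-3,4,5,8-tetrahydro-2H-chromen-2-yl]phenyl acetate (acetylated para-dienone, C8 epimers, not isolated) | COC1=CC(=O)C2=C(O[C@H](c3ccc(OC(C)=O)cc3)CC2=O)C1CC=C(C)C
F5 | step 4 | 4-[(2S)-5-hydroxy-7-methoxy-8-(3-methylbut-2-en-1-yl)-4-oxochroman-2-yl]phenyl acetate | COc1cc(O)c2c(c1CC=C(C)C)O[C@H](c1ccc(OC(C)=O)cc1)CC2=O
F6 | step 2 | 4-(tetrahydro-2H-pyran-2-yloxy)benzaldehyde (racemic) | O=Cc1ccc(OC2CCCCO2)cc1
F7 | step 2 | 3-hydroxy-1-[2-hydroxy-4-methoxy-6-(3-methylbut-2-en-1-yloxy)phenyl]-3-[4-(tetrahydro-2H-pyran-2-yloxy)phenyl]propan-1-one (stereoisomer mixture, not isolated) | COc1cc(O)c(C(=O)CC(O)c2ccc(OC3CCCCO3)cc2)c(OCC=C(C)C)c1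
F8 | step 2 | (E)-1-[2-hydroxy-4-methoxy-6-(3-methylbut-2-en-1-yloxy)phenyl]-3-[4-(tetrahydro-2H-pyran-2-yloxy)phenyl]prop-2-en-1-one (racemic at the acetal carbon) | COc1cc(O)c(C(=O)/C=C/c2ccc(OC3CCCCO3)cc2)c(OCC=C(C)C)c1
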